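**Retrosynthetic overview**
- The strategy rests on the vicinal oxygens of ring C, C3–OH and C4=O. They map onto the C3=C4 bond of a flav-3-ene whose C4 is benzylic to the electron-rich ring A. Target 18 ← diacetate 17 ← cis-epoxide 15, opened only at C4 by DMSO and oxidised there.
- Epoxide 15 ← (2S)-flav-3-ene diacetate 14 by catalyst-controlled oxygen-atom transfer anti to the 2-aryl group (sets C3, closes the oxirane).
- 14 ← (2S,4S)-flavan-4-ol 13 by dehydration ← racemic flavanone 12 by transfer-hydrogenative kinetic resolution (sets C2).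
- 12 ← chalcone 9 by oxa-Michael closure through the unhindered phenol (prenyl ends at C6) ← acetophenone 5 + aldehyde 7 (Claisen–Schmidt).
- Ring order: rings A and B come from the starting materials, ring C is closed in step 6, the oxirane is closed in step 11 and opened in step 12.

Key step: step 11

Assumption: the sense of both chiral catalysts is assigned by analogy with 4-chromanone (transfer hydrogenation) and 2,2-dimethyl-2H-chromene (epoxidation); if either proved opposite, the enantiomeric catalyst would be used. Prenyl = 3-methylbut-2-enyl.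

**Step 1**
Reactants: 1 2',6'-dihydroxy-4'-methoxyacetophenone; 2 prenyl bromide
Product: 3 1-[2,6-dihydroxy-4-methoxy-3-(3-methylbut-2-enyl)phenyl]ethanone
Conditions: 2 (1.0 equiv), 10% aq. KOH, 0 °C → rt; chromatography
Reagents that add atoms: none
Why: Nuclear C-prenylation of the acylresorcinol phenoxide in water (SN2 on the allylic bromide); 1 is symmetric, so the two open ring positions are equivalent and one mono-C-prenyl isomer should form beside separable O-prenyl and bis-prenyl by-products.

**Step 2**
Reactants: 3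
Product: 4 1-[6-(tert-butyldimethylsilyloxy)-2-hydroxy-4-methoxy-3-prenylphenyl]ethanone
Conditions: TBSCl (1.05 equiv), imidazole, DMF, 0 °C
Reagents that add atoms: tert-butyldimethylsilyl chloride, CC(C)(C)[Si](C)(C)Cl
Why: Selective silyl ether formation should take the hydroxyl next to the ring CH, because the other one is crowded by the prenyl group and stays hydrogen-bonded to the carbonyl; this marks the oxygen that later becomes O1.

**Step 3**
Reactants: 4
Product: 5 1-[6-(tert-butyldimethylsilyloxy)-4-methoxy-2-(methoxymethoxy)-3-prenylphenyl]ethanone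
Conditions: MOMCl (3 equiv), iPr2NEt (4 equiv), CH2Cl2, 0 → 40 °C
Reagents that add atoms: chloromethyl methyl ether, COCCl
Why: The remaining hindered, chelated phenol is etherified by the small, reactive chloromethyl ether to a base-stable MOM acetal, which fixes it as the future 5-oxygen.

**Step 4**
Reactants: 6 isovanillin
Product: 7 4-methoxy-3-(methoxymethoxy)benzaldehyde
Conditions: MOMCl, iPr2NEt, CH2Cl2, 0 °C → rt
Reagents that add atoms: chloromethyl methyl ether, COCCl
Why: Standard MOM etherification of the phenol keeps the aldehyde partner neutral in the aldol step.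

**Step 5**
Reactants: 5; 7
Product: 9 (E)-1-[6-hydroxy-4-methoxy-2-(methoxymethoxy)-3-prenylphenyl]-3-[4-methoxy-3-(methoxymethoxy)phenyl]prop-2-en-1-one, via desilylated acetophenone phenoxide 8 (not isolated)
Conditions: 50% aq. KOH (excess), EtOH, 0 °C → rt; AcOH to pH 6
Reagents that add atoms: none
Why: Hydroxide cleaves the aryl silyl ether and then drives the Claisen–Schmidt condensation (aldol addition, E1cB dehydration) to the E-enone, while both MOM acetals are inert to base.

**Step 6**
Reactants: 9
Product: 10 rac-7-methoxy-2-[4-methoxy-3-(methoxymethoxy)phenyl]-5-(methoxymethoxy)-6-prenylchroman-4-one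
Conditions: NaOAc (5 equiv), EtOH, reflux
Reagents that add atoms: none
Why: The only free phenol, the one next to the ring CH, adds to the enone in a reversible 6-endo oxa-Michael closure that lies on the flavanone side for 6'-alkoxy-2'-hydroxychalcones, so ring C forms with the prenyl group at C6 and not C8; C2 is racemic here.

**Step 7**
Reactants: 10
Product: 11 rac-5-hydroxy-2-(3-hydroxy-4-methoxyphenyl)-7-methoxy-6-prenylchroman-4-one
Conditions: 3 M aq. HCl–MeOH (1:5), 40 °C, short reaction time
Reagents that add atoms: none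
Why: Acid-catalysed acetal methanolysis removes both MOM groups on the acid-stable, still racemic flavanone, under conditions that prenylated flavanones tolerate for short times.

**Step 8**
Reactants: 11
Product: 12 rac-5-acetoxy-2-(3-acetoxy-4-methoxyphenyl)-7-methoxy-6-prenylchroman-4-one
Conditions: Ac2O, pyridine, DMAP (cat.), CH2Cl2, 0 °C → rt
Reagents that add atoms: acetic anhydride, CC(=O)OC(C)=O
Why: DMAP-catalysed acylation esterifies both phenols, including the chelated 5-OH; the acetates lower the donor strength of ring A for the later epoxide and are removed last.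

**Step 9**
Reactants: 12
Product: 13 (2S,4S)-5-acetoxy-2-(3-acetoxy-4-methoxyphenyl)-7-methoxy-6-prenylchroman-4-ol (2,4-cis)
Conditions: RuCl[(S,S)-TsDPEN](p-cymene) (2 mol%), HCO2H–Et3N (5:2), EtOAc, rt, stopped near half conversion; chromatography
Reagents that add atoms: none
Why: Noyori–Ikariya asymmetric transfer hydrogenation used as a kinetic resolution of a racemic flavanone: the (S,S)-catalyst gives the (4S)-carbinol and is fast only when that face is also anti to the 2-aryl group, so the (2S)-ketone should give the cis (2S,4S)-alcohol while the (2R)-ketone is left and separated; the outer-sphere hydride/proton transfer gives the neutral alcohol directly, so acetyl migration from O5 is not expected, and the prenyl alkene is not reduced.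

**Step 10**
Reactants: 13
Product: 14 (2S)-5-acetoxy-2-(3-acetoxy-4-methoxyphenyl)-7-methoxy-6-prenyl-2H-chromene
Conditions: Martin sulfurane (1.3 equiv), CH2Cl2, −20 °C → rt; Et3N-deactivated silica, under argon
Reagents that add atoms: none
Why: Martin sulfurane dehydration: the benzylic C4 hydroxyl becomes an alkoxysulfonium leaving group that ionises with help from ring A and loses H3 without Brønsted acid, so the C2–O bond, which would ionise and racemise under acid, is untouched and C2 stays S.

**Step 11**
Reactants: 14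
Product: 15 (2R,3S,4S)-5-acetoxy-2-(3-acetoxy-4-methoxyphenyl)-3,4-epoxy-7-methoxy-6-prenylchroman (oxirane anti to the 2-aryl group)
Conditions: (S,S)-Jacobsen Mn(III)–salen chloride (5 mol%), 4-phenylpyridine N-oxide (20 mol%), aq. NaOCl buffered to pH 11.3, CH2Cl2, 0 °C; organic phase dried over K2CO3, concentrated cold, used at once
Reagents that add atoms: sodium hypochlorite, [Na+].[O-]Cl
Why: Hypochlorite oxidises the Mn(III)–salen to a Mn(V)=O species that approaches the cis C3=C4 bond side-on, bonds oxygen to C3 to give a C4 radical stabilised by ring A, and collapses by C4–O bond formation, as in the Jacobsen–Katsuki epoxidation of 2,2-dimethyl-2H-chromenes. The oxirane is closed as a three-membered ring by this stepwise oxygen-atom transfer (radical recombination at C4), cis-fused to the pyran. C3 and C4 are set together by the catalyst: the (S,S) enantiomer gives (3S,4S)-epoxychromans, which in 14 is the face anti to the 2-aryl group, so catalyst and substrate bias should reinforce each other. Site selectivity over the prenyl alkene is needed; it should follow from the catalyst's strong preference for cis-disubstituted aryl-conjugated alkenes over an isolated trisubstituted one, and hypochlorite at pH 11 does not epoxidise alkenes by itself. The 5-acetoxy group lowers the donor strength of ring A so that the benzylic epoxide should survive the cold basic two-phase medium.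

**Step 12**
Reactants: 15
Product: 17 (2R,3R)-5-acetoxy-2-(3-acetoxy-4-methoxyphenyl)-3-hydroxy-7-methoxy-6-prenylchroman-4-one, via C4 alkoxysulfonium triflate 16 (not isolated)
Conditions: DMSO (20 equiv) premixed with TfOH (1.05 equiv), CH2Cl2, −40 → 0 °C; then iPr2NEt (3 equiv), 0 °C → rt
Reagents that add atoms: dimethyl sulfoxide, CS(C)=O
Why: Epoxide-to-α-hydroxy-ketone oxidation of the Kornblum/Swern type: the protonated oxirane opens only at benzylic C4 (cation stabilised by O1 and 7-OMe), DMSO oxygen is captured there, and the amine forms the sulfur ylide that removes H4 and expels dimethyl sulfide, so the C3–O bond is never broken and the 3-hydroxyl stays trans to the aryl group, giving (2R,3R).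

**Step 13**
Reactants: 17
Product: 18 (2R,3R)-3,5-dihydroxy-2-(3-hydroxy-4-methoxyphenyl)-7-methoxy-6-prenylchroman-4-one (target)
Conditions: 0.5 M HCl in MeOH, rt
Reagents that add atoms: none
Why: Acid-catalysed transesterification of the two aryl acetates with methanol; no base is present, so the base-sensitive trans-dihydroflavonol is not epimerised or ring-opened, and dilute acid at room temperature should leave the prenyl group alone.

**Compound list**
1 | 2',6'-dihydroxy-4'-methoxyacetophenone | COc1cc(O)c(C(C)=O)c(O)c1 | starting material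
2 | prenyl bromide (1-bromo-3-methylbut-2-ene) | CC(C)=CCBr | starting material
3 | 1-[2,6-dihydroxy-4-methoxy-3-prenylphenyl]ethanone | CC(=O)c1c(O)cc(OC)c(CC=C(C)C)c1O | intermediate
4 | 1-[6-(tert-butyldimethylsilyloxy)-2-hydroxy-4-methoxy-3-prenylphenyl]ethanone | CC(=O)c1c(O[Si](C)(C)C(C)(C)C)cc(OC)c(CC=C(C)C)c1O | intermediate
5 | 1-[6-(tert-butyldimethylsilyloxy)-4-methoxy-2-(methoxymethoxy)-3-prenylphenyl]ethanone | CC(=O)c1c(O[Si](C)(C)C(C)(C)C)cc(OC)c(CC=C(C)C)c1OCOC | intermediate
6 | isovanillin (3-hydroxy-4-methoxybenzaldehyde) | COc1ccc(C=O)cc1O | starting material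
7 | 4-methoxy-3-(methoxymethoxy)benzaldehyde | COc1ccc(C=O)cc1OCOC | intermediate
8 | 1-[6-hydroxy-4-methoxy-2-(methoxymethoxy)-3-prenylphenyl]ethanone (present as its potassium phenoxide, not isolated) | CC(=O)c1c(O)cc(OC)c(CC=C(C)C)c1OCOC | intermediate
9 | (E)-1-[6-hydroxy-4-methoxy-2-(methoxymethoxy)-3-prenylphenyl]-3-[4-methoxy-3-(methoxymethoxy)phenyl]prop-2-en-1-one | COc1ccc(/C=C/C(=O)c2c(O)cc(OC)c(CC=C(C)C)c2OCOC)cc1OCOC | intermediate
10 | rac-7-methoxy-2-[4-methoxy-3-(methoxymethoxy)phenyl]-5-(methoxymethoxy)-6-prenylchroman-4-one | COc1ccc(C2Oc3cc(OC)c(CC=C(C)C)c(OCOC)c3C(=O)C2)cc1OCOC | intermediate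
11 | rac-5-hydroxy-2-(3-hydroxy-4-methoxyphenyl)-7-methoxy-6-prenylchroman-4-one | COc1ccc(C2Oc3cc(OC)c(CC=C(C)C)c(O)c3C(=O)C2)cc1O | intermediate
12 | rac-5-acetoxy-2-(3-acetoxy-4-methoxyphenyl)-7-methoxy-6-prenylchroman-4-one | COc1ccc(C2Oc3cc(OC)c(CC=C(C)C)c(OC(C)=O)c3C(=O)C2)cc1OC(C)=O | intermediate
13 | (2S,4S)-5-acetoxy-2-(3-acetoxy-4-methoxyphenyl)-7-methoxy-6-prenylchroman-4-ol | COc1ccc([C@H]2Oc3cc(OC)c(CC=C(C)C)c(OC(C)=O)c3[C@@H](O)C2)cc1OC(C)=O | intermediate
14 | (2S)-5-acetoxy-2-(3-acetoxy-4-methoxyphenyl)-7-methoxy-6-prenyl-2H-chromene | COc1ccc([C@H]2Oc3cc(OC)c(CC=C(C)C)c(OC(C)=O)c3C=C2)cc1OC(C)=O | intermediate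
15 | (2R,3S,4S)-5-acetoxy-2-(3-acetoxy-4-methoxyphenyl)-3,4-epoxy-7-methoxy-6-prenylchroman | COc1ccc([C@H]2Oc3cc(OC)c(CC=C(C)C)c(OC(C)=O)c3[C@@H]4O[C@H]24)cc1OC(C)=O | intermediate
16 | (2R,3R,4RS)-5-acetoxy-2-(3-acetoxy-4-methoxyphenyl)-4-(dimethylsulfoniooxy)-3-hydroxy-7-methoxy-6-prenylchroman triflate (not isolated) | COc1ccc([C@H]2Oc3cc(OC)c(CC=C(C)C)c(OC(C)=O)c3C(O[S+](C)C)[C@@H]2O)cc1OC(C)=O.[O-]S(=O)(=O)C(F)(F)F | intermediate
17 | (2R,3R)-5-acetoxy-2-(3-acetoxy-4-methoxyphenyl)-3-hydroxy-7-methoxy-6-prenylchroman-4-one | COc1ccc([C@H]2Oc3cc(OC)c(CC=C(C)C)c(OC(C)=O)c3C(=O)[C@@H]2O)cc1OC(C)=O | intermediate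
18 | (2R,3R)-3,5-dihydroxy-2-(3-hydroxy-4-methoxyphenyl)-7-methoxy-6-prenylchroman-4-one | COc1ccc([C@H]2Oc3cc(OC)c(CC=C(C)C)c(O)c3C(=O)[C@@H]2O)cc1O | target

**Step count**
Total: 13 steps. Longest linear sequence: 12 steps (1 → 18 through steps 1–3 and 5–13; step 4 is a one-step branch).

**Steps most likely to fail**

Step 11. Oxygen transfer may go partly to the prenyl alkene or to the wrong face, and the very labile benzylic oxirane may open by water or trace acid before it is used. The fallback forms the C3–O bond by enolate hydroxylation of a resolved flavanone instead of chromene epoxidation. It sets out from 10. Transfer hydrogenation with RuCl[(R,R)-TsDPEN](p-cymene) and HCO2H–Et3N, taken beyond half conversion, would leave (2S)-7-methoxy-2-[4-methoxy-3-(methoxymethoxy)phenyl]-5-(methoxymethoxy)-6-prenylchroman-4-one F1 and would convert the (2R)-ketone into the separable (2R,4R)-configured chroman-4-ol bis-MOM ether F2. Deprotonation of F1 with LiHMDS in THF at −78 °C (kept cold to outrun β-elimination of the phenoxide) and trapping with 2-(phenylsulfonyl)-3-phenyloxaziridine anti to the 2-aryl group should give the (2R,3R)-3-hydroxyflavanone bis-MOM ether F3. Methanolic HCl then removes both MOM groups, and the fallback comes back to the route at 18.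

Step 12. The C4 cation may undergo a 1,2-hydride shift to the flavan-3-one or be captured by the neighbouring 5-acetoxy carbonyl, and C3 may epimerise during the amine step. The fallback sets out from 15. Hydrolytic opening in wet THF with a trace of PPTS should give the (2R,3S,4RS)-5-acetoxy-2-(3-acetoxy-4-methoxyphenyl)-7-methoxy-6-prenylchroman-3,4-diol F4, again with the C3–O bond intact. The electron-rich benzylic C4 carbinol is then oxidised chemoselectively with DDQ in CH2Cl2 at rt, and the fallback comes back at 17.

Step 9. The peri-acetoxy group may crowd the carbonyl so that the catalyst discriminates poorly between the flavanone enantiomers or reduces too slowly. The fallback sets out from 12. Reduction with NaBH4/CeCl3 in MeOH–THF at −40 °C (hydride anti to the aryl group) should give the racemic cis-5-acetoxy-2-(3-acetoxy-4-methoxyphenyl)-7-methoxy-6-prenylchroman-4-ol F5. Acylative kinetic resolution with Pseudomonas cepacia lipase and vinyl acetate in MTBE should esterify the (4R)-carbinol to the (2R,4R)-4,5-diacetoxy-2-(3-acetoxy-4-methoxyphenyl)-7-methoxy-6-prenylchroman F6. The unreacted (2S,4S)-alcohol is 13, where the fallback comes back.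

**Further compounds**
F1 | step 11 | (2S)-7-methoxy-2-[4-methoxy-3-(methoxymethoxy)phenyl]-5-(methoxymethoxy)-6-prenylchroman-4-one | COc1ccc([C@H]2Oc3cc(OC)c(CC=C(C)C)c(OCOC)c3C(=O)C2)cc1OCOC
F2 | step 11 | (2R,4R)-7-methoxy-2-[4-methoxy-3-(methoxymethoxy)phenyl]-5-(methoxymethoxy)-6-prenylchroman-4-ol | COc1ccc([C@@H]2Oc3cc(OC)c(CC=C(C)C)c(OCOC)c3[C@H](O)C2)cc1OCOC
F3 | step 11 | (2R,3R)-3-hydroxy-7-methoxy-2-[4-methoxy-3-(methoxymethoxy)phenyl]-5-(methoxymethoxy)-6-prenylchroman-4-one | COc1ccc([C@H]2Oc3cc(OC)c(CC=C(C)C)c(OCOC)c3C(=O)[C@@H]2O)cc1OCOC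
F4 | step 12 | (2R,3S,4RS)-5-acetoxy-2-(3-acetoxy-4-methoxyphenyl)-7-methoxy-6-prenylchroman-3,4-diol | COc1ccc([C@H]2Oc3cc(OC)c(CC=C(C)C)c(OC(C)=O)c3C(O)[C@@H]2O)cc1OC(C)=O
F5 | step 9 | racemic cis-5-acetoxy-2-(3-acetoxy-4-methoxyphenyl)-7-methoxy-6-prenylchroman-4-ol (both enantiomers written) | COc1ccc([C@H]2Oc3cc(OC)c(CC=C(C)C)c(OC(C)=O)c3[C@@H](O)C2)cc1OC(C)=O.COc1ccc([C@@H]2Oc3cc(OC)c(CC=C(C)C)c(OC(C)=O)c3[C@H](O)C2)cc1OC(C)=O
F6 | step 9 | (2R,4R)-4,5-diacetoxy-2-(3-acetoxy-4-methoxyphenyl)-7-methoxy-6-prenylchroman | COc1ccc([C@@H]2Oc3cc(OC)c(CC=C(C)C)c(OC(C)=O)c3[C@H](OC(C)=O)C2)cc1OC(C)=O
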